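**Retrosynthetic overview**

- The target comes from its tri-O-benzyl ether by hydrogenolysis. Ring A (the butenolide: O1, C2 carbonyl, C3–OMe, C4–aryl, quaternary C5) is the last ring made; ring B (catechol arene) and the chroman (benzene ring C, pyran ring D) are bought ready-made.
- Ring A is disconnected to an (aS)-2-methoxy-2,3-allenoic acid and 1,2-bis(benzyloxy)-4-iodobenzene. One palladium-catalysed coupling–cyclisation closes the ring through O1–C5, forms C4–aryl and turns the allene axis into the C5 centre.
- Enabling feature: in ring A the O1–C5 bond is allylic to the C3=C4 double bond and C4 carries the aryl group, so C2, C3, C4, C5 are the carboxyl carbon and the three cumulated carbons of a 2,3-allenoic acid. The two exocyclic groups on C5 lie above and below ring A just as the substituents of one allene terminus lie above and below the plane of the other.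
- The allene axis comes from a catalytic asymmetric phase-transfer benzylation of racemic 1-tert-butyl 5-methyl 2-methoxypenta-2,3-dienedioate (two steps from methyl 4-methoxy-3-oxobutanoate) with the (3R)-chromanylmethyl bromide.
- The bromide comes from 2,2-dimethyl-2H-chromene-6-carbonitrile; the carbinol centre of ring D is set first by asymmetric epoxidation and benzylic C–O hydrogenolysis.

Key step: step 12

Remark: the sense of induction of the phase-transfer catalyst in step 9 cannot be predicted for the methoxy-substituted substrate; the catalyst enantiomer that gives the (aS) axis is to be assigned by a trial. Butenolide numbering throughout: O1, C2 (C=O), C3 (OMe), C4 (aryl), C5 (quaternary).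

**Route**

Step 1
Reactants: 1 2,2-dimethyl-2H-chromene-6-carbonitrile
Product: 2 (3R,4R)-3,4-epoxy-2,2-dimethylchromane-6-carbonitrile
Conditions: NaOCl (aq., pH 11.3), (R,R)-[N,N′-bis(3,5-di-tert-butylsalicylidene)-1,2-cyclohexanediaminato]manganese chloride (4 mol%), 4-phenylpyridine N-oxide (cat.), CH2Cl2, 0 °C
Reagents that add atoms: sodium hypochlorite, [Na+].[O-]Cl
Why: Jacobsen–Katsuki epoxidation, for which the cis, aryl-conjugated C3=C4 olefin of a 2,2-dimethylchromene is a privileged substrate; the (R,R)-ligand is expected to deliver oxygen to the face that gives the (3R,4R)-epoxide and so fixes the later carbinol centre.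

Step 2
Reactants: 2 (3R,4R)-3,4-epoxy-2,2-dimethylchromane-6-carbonitrile
Product: 3 (3R)-3-hydroxy-2,2-dimethylchromane-6-carbonitrile
Conditions: H2 (1 atm), 10% Pd/C, EtOAc, rt
Reagents that add atoms: none
Why: Catalytic hydrogenolysis of a benzylic epoxide should cleave only the benzylic C4–O bond, so the C3–O bond and the (3R) configuration are kept, and the aryl nitrile should survive at 1 atm under neutral conditions.

Step 3
Reactants: 3 (3R)-3-hydroxy-2,2-dimethylchromane-6-carbonitrile
Product: 4 (3R)-3-(benzyloxy)-2,2-dimethylchromane-6-carbonitrile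
Conditions: NaH, BnBr, Bu4NI (cat.), DMF, 0 °C to rt
Reagents that add atoms: benzyl bromide, BrCc1ccccc1
Why: Williamson ether synthesis in which the sodium alkoxide of the hindered secondary alcohol is benzylated under iodide catalysis, the aryl nitrile having no acidic α-hydrogen.

Step 4
Reactants: 4 (3R)-3-(benzyloxy)-2,2-dimethylchromane-6-carbonitrile
Product: 5 (3R)-3-(benzyloxy)-2,2-dimethylchromane-6-carbaldehyde
Conditions: DIBAL-H, toluene, −78 °C; then 1 M HCl
Reagents that add atoms: water, O
Why: Partial reduction of an aryl nitrile with DIBAL-H stops at the N-aluminoimine at low temperature, and acidic work-up hydrolyses it to the aldehyde without touching the benzyl ether.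

Step 5
Reactants: 5 (3R)-3-(benzyloxy)-2,2-dimethylchromane-6-carbaldehyde
Product: 6 [(3R)-3-(benzyloxy)-2,2-dimethylchroman-6-yl]methanol
Conditions: NaBH4, MeOH, 0 °C
Reagents that add atoms: none
Why: Borohydride reduction of the aryl aldehyde gives the primary benzylic alcohol chemoselectively and leaves the stereocentre untouched.

Step 6
Reactants: 6 [(3R)-3-(benzyloxy)-2,2-dimethylchroman-6-yl]methanol
Product: 7 (3R)-3-(benzyloxy)-6-(bromomethyl)-2,2-dimethylchromane
Conditions: CBr4, PPh3, CH2Cl2, 0 °C; used at once
Reagents that add atoms: carbon tetrabromide, BrC(Br)(Br)Br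
Why: The Appel reaction converts the primary benzylic alcohol into the bromide under neutral conditions that the benzyl ether tolerates.

Step 7
Reactants: 8 methyl 4-methoxy-3-oxobutanoate
Product: 9 1-tert-butyl 5-methyl 2-methoxy-3-oxopentanedioate (racemic)
Conditions: LDA (2.2 equiv), THF, −78 to 0 °C; Boc2O, −78 °C; AcOH quench
Reagents that add atoms: di-tert-butyl dicarbonate, CC(C)(C)OC(=O)OC(=O)OC(C)(C)C
Why: γ-Acylation of a β-keto ester dianion, in which the second deprotonation takes place at the methoxy-bearing γ-carbon and this more reactive terminus is C-acylated by Boc2O, placing the acid-labile ester on the methoxy side.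

Step 8
Reactants: 9 1-tert-butyl 5-methyl 2-methoxy-3-oxopentanedioate
Product: 10 1-tert-butyl 5-methyl 2-methoxypenta-2,3-dienedioate (racemic axis)
Conditions: 2-chloro-1,3-dimethylimidazolinium chloride, Et3N, CH2Cl2, 0 °C
Reagents that add atoms: none
Why: Dehydration of a 3-oxoglutarate to an allene-1,3-dicarboxylate, by O-activation of the enol with the chloroamidinium salt and E1cB loss of 1,3-dimethylimidazolidin-2-one, builds the cumulated unit, whose racemic axis is erased in the next step.

Step 9
Reactants: 10 1-tert-butyl 5-methyl 2-methoxypenta-2,3-dienedioate, 7 (3R)-3-(benzyloxy)-6-(bromomethyl)-2,2-dimethylchromane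
Product: 11 1-tert-butyl 5-methyl (aS)-4-{[(3R)-3-(benzyloxy)-2,2-dimethylchroman-6-yl]methyl}-2-methoxypenta-2,3-dienedioate
Conditions: homochiral N-spiro bis(binaphthyl) quaternary ammonium bromide bearing 3,4,5-trifluorophenyl groups (3 mol%, the enantiomer that gives the drawn axial configuration), Cs2CO3, toluene, −20 °C
Reagents that add atoms: none
Why: Asymmetric phase-transfer C-alkylation of an allene-1,3-dicarboxylate, in which deprotonation of the allenic CH gives a planar cumulenolate, the chiral ammonium cation shields one of its faces, and the reactive benzylic bromide attacks the unhindered CH terminus and not the terminus flanked by methoxy and tert-butyl ester, so that the (aS) axis is set under catalyst control with the remote (3R) centre as a bystander.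

Step 10
Reactants: 11 1-tert-butyl 5-methyl (aS)-4-{[(3R)-3-(benzyloxy)-2,2-dimethylchroman-6-yl]methyl}-2-methoxypenta-2,3-dienedioate
Product: 12 (aS)-4-{[(3R)-3-(benzyloxy)-2,2-dimethylchroman-6-yl]methyl}-2-methoxy-5-methoxy-5-oxopenta-2,3-dienoic acid
Conditions: TFA–CH2Cl2 (1:4), 0 °C
Reagents that add atoms: none
Why: Acidolysis of the tert-butyl ester (E1 loss of 2-methylpropene) frees the carboxylic acid while the methyl ester, the benzyl ether and the allene axis, which carries no allenic hydrogen, should be unaffected.

Step 11
Reactants: 13 1,2-bis(benzyloxy)benzene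
Product: 14 1,2-bis(benzyloxy)-4-iodobenzene
Conditions: NIS, TFA (cat.), MeCN, rt
Reagents that add atoms: N-iodosuccinimide, O=C1CCC(=O)N1I
Why: Electrophilic aromatic iodination with acid-activated NIS takes place para to one benzyloxy group, the only unhindered activated position of the symmetrical diether.

Step 12
Reactants: 12 (aS)-4-{[(3R)-3-(benzyloxy)-2,2-dimethylchroman-6-yl]methyl}-2-methoxy-5-methoxy-5-oxopenta-2,3-dienoic acid, 14 1,2-bis(benzyloxy)-4-iodobenzene
Product: 15 methyl (2S)-2-{[(3R)-3-(benzyloxy)-2,2-dimethylchroman-6-yl]methyl}-3-[3,4-bis(benzyloxy)phenyl]-4-methoxy-5-oxo-2,5-dihydrofuran-2-carboxylate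
Conditions: Pd(PPh3)4 (5 mol%), Ag2CO3 (5 mol%), i-Pr2NEt (1.2 equiv), MeCN, 70 °C
Reagents that add atoms: none
Why: Oxidative addition of 14 to zerovalent palladium gives an arylpalladium iodide that binds the distal C4=C5 π-bond of the allenoate salt, the carboxylate oxygen attacks the allene terminus C5 anti to palladium (oxypalladation), and reductive elimination from the C4-palladated lactone forms the C4–aryl bond, so that ring A, the O1–C5 bond, the C4–aryl bond and the quaternary centre arise in one operation. The closest known reaction type is the palladium-catalysed coupling–cyclisation of 2,3-allenoic acid amine salts with aryl iodides under silver carbonate co-catalysis, a reaction class in which axial chirality is passed on to C5 of the butenolide. Ring A is closed in a 5-endo-trig mode by O–C bond formation at the sp2 terminus of the cumulene, which is feasible because the π-lobes of C4=C5 lie in the plane of the carboxyl-bearing terminus and therefore in the plane of the forming ring. The new stereocentre C5 is controlled by the allene axis alone, since CO2Me and the chromanylmethyl group stand above and below that plane and keep their places while oxygen enters in-plane from the carboxyl side, so the (aS) axis should give (S)-C5 whichever face palladium occupies. The step needs regioselectivity (aryl to the central carbon, oxygen to the ester-bearing terminus), secured because the tethered carboxylate can reach only C5 in a five-membered array and outcompetes the neutral methyl ester carbonyl, and it needs stereospecificity, secured by the fully substituted allene (no allenic hydrogen to exchange) and the mild amine base.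

Step 13
Reactants: 15 methyl (2S)-2-{[(3R)-3-(benzyloxy)-2,2-dimethylchroman-6-yl]methyl}-3-[3,4-bis(benzyloxy)phenyl]-4-methoxy-5-oxo-2,5-dihydrofuran-2-carboxylate
Product: 16 methyl (2S)-3-(3,4-dihydroxyphenyl)-2-{[(3R)-3-hydroxy-2,2-dimethylchroman-6-yl]methyl}-4-methoxy-5-oxo-2,5-dihydrofuran-2-carboxylate (target)
Conditions: H2 (1 atm), Pd(OH)2/C, EtOAc–MeOH, rt
Reagents that add atoms: none
Why: Hydrogenolysis of the three O-benzyl ethers should release the catechol and the chromanol while the tetrasubstituted, conjugated C3=C4 bond of ring A, the methyl ester and both stereocentres are left alone.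

**Compound list**

1 | 2,2-dimethyl-2H-chromene-6-carbonitrile | N#Cc1ccc2c(c1)C=CC(C)(C)O2 | starting material
2 | (3R,4R)-3,4-epoxy-2,2-dimethylchromane-6-carbonitrile | N#Cc1ccc2c(c1)[C@H]1O[C@H]1C(C)(C)O2 | intermediate
3 | (3R)-3-hydroxy-2,2-dimethylchromane-6-carbonitrile | N#Cc1ccc2c(c1)C[C@@H](O)C(C)(C)O2 | intermediate
4 | (3R)-3-(benzyloxy)-2,2-dimethylchromane-6-carbonitrile | N#Cc1ccc2c(c1)C[C@@H](OCc1ccccc1)C(C)(C)O2 | intermediate
5 | (3R)-3-(benzyloxy)-2,2-dimethylchromane-6-carbaldehyde | O=Cc1ccc2c(c1)C[C@@H](OCc1ccccc1)C(C)(C)O2 | intermediate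
6 | [(3R)-3-(benzyloxy)-2,2-dimethylchroman-6-yl]methanol | OCc1ccc2c(c1)C[C@@H](OCc1ccccc1)C(C)(C)O2 | intermediate
7 | (3R)-3-(benzyloxy)-6-(bromomethyl)-2,2-dimethylchromane | BrCc1ccc2c(c1)C[C@@H](OCc1ccccc1)C(C)(C)O2 | intermediate
8 | methyl 4-methoxy-3-oxobutanoate | COCC(=O)CC(=O)OC | starting material
9 | 1-tert-butyl 5-methyl 2-methoxy-3-oxopentanedioate (racemic) | COC(=O)CC(=O)C(OC)C(=O)OC(C)(C)C | intermediate
10 | 1-tert-butyl 5-methyl 2-methoxypenta-2,3-dienedioate (racemic axis) | COC(=O)C=C=C(OC)C(=O)OC(C)(C)C | intermediate
11 | 1-tert-butyl 5-methyl (aS)-4-{[(3R)-3-(benzyloxy)-2,2-dimethylchroman-6-yl]methyl}-2-methoxypenta-2,3-dienedioate | COC(=O)C(Cc1ccc2c(c1)C[C@@H](OCc1ccccc1)C(C)(C)O2)=[C@]=C(OC)C(=O)OC(C)(C)C | intermediate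
12 | (aS)-4-{[(3R)-3-(benzyloxy)-2,2-dimethylchroman-6-yl]methyl}-2-methoxy-5-methoxy-5-oxopenta-2,3-dienoic acid | COC(=O)C(Cc1ccc2c(c1)C[C@@H](OCc1ccccc1)C(C)(C)O2)=[C@]=C(OC)C(=O)O | intermediate
13 | 1,2-bis(benzyloxy)benzene | c1ccc(COc2ccccc2OCc2ccccc2)cc1 | starting material
14 | 1,2-bis(benzyloxy)-4-iodobenzene | Ic1ccc(OCc2ccccc2)c(OCc2ccccc2)c1 | intermediate
15 | methyl (2S)-2-{[(3R)-3-(benzyloxy)-2,2-dimethylchroman-6-yl]methyl}-3-[3,4-bis(benzyloxy)phenyl]-4-methoxy-5-oxo-2,5-dihydrofuran-2-carboxylate | COC(=O)[C@@]1(Cc2ccc3c(c2)C[C@@H](OCc2ccccc2)C(C)(C)O3)OC(=O)C(OC)=C1c1ccc(OCc2ccccc2)c(OCc2ccccc2)c1 | intermediate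
16 | methyl (2S)-3-(3,4-dihydroxyphenyl)-2-{[(3R)-3-hydroxy-2,2-dimethylchroman-6-yl]methyl}-4-methoxy-5-oxo-2,5-dihydrofuran-2-carboxylate | COC(=O)[C@@]1(Cc2ccc3c(c2)C[C@@H](O)C(C)(C)O3)OC(=O)C(OC)=C1c1ccc(O)c(O)c1 | target

**Totals**

Total step count: 13.
Longest linear sequence: 10 steps (steps 1–6, 9, 10, 12, 13).

**Steps most likely to fail**

Step 12. The transfer of axial to central chirality may erode if the allene racemises by reversible addition of iodide, phosphine or amine to its central carbon, or if carbopalladation to a planar allyl-palladium species outruns oxypalladation. Silver- or base-induced cycloisomerisation without aryl transfer may also compete. The fallback sets out from 12 and comes back at 15. Treatment of 12 with CuBr2 in aqueous acetone at 65 °C (bromolactonisation of a 2,3-allenoic acid, with the carboxylate bound to divalent copper delivering oxygen to C5 in the same in-plane 5-endo mode) should give methyl (2R)-2-{[(3R)-3-(benzyloxy)-2,2-dimethylchroman-6-yl]methyl}-3-bromo-4-methoxy-5-oxo-2,5-dihydrofuran-2-carboxylate F1. It has the same spatial arrangement at the quaternary carbon as 15; the descriptor changes only because bromine raises the rank of the neighbouring ring carbon. Suzuki–Miyaura coupling of F1 with commercial 3,4-bis(benzyloxy)phenylboronic acid (Pd(PPh3)4, K2CO3, toluene–EtOH–H2O, 80 °C) then gives 15.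

Step 9. Facial discrimination of the cumulenolate by the chiral cation may be poor with methoxy in place of the alkyl group of the known substrates, and part of the alkylation may go to the methoxy-bearing terminus. The fallback sets out from 10 (with 7) and comes back at 12. Alkylation with achiral Bu4NBr and K2CO3 in toluene should give 11 together with its axial epimer, 1-tert-butyl 5-methyl (aR)-4-{[(3R)-3-(benzyloxy)-2,2-dimethylchroman-6-yl]methyl}-2-methoxypenta-2,3-dienedioate F2. Acidolysis of the mixture as in step 10 gives 12 and the (aR)-acid, (aR)-4-{[(3R)-3-(benzyloxy)-2,2-dimethylchroman-6-yl]methyl}-2-methoxy-5-methoxy-5-oxopenta-2,3-dienoic acid F3. Classical resolution of the allenoic acids by fractional crystallisation with 1-phenylethylamine (whichever enantiomer makes the salt of 12 the less soluble one) gives the 1-phenylethylammonium salt of 12 F4. Partition of F4 between EtOAc and dilute aqueous KHSO4 returns 12.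

Step 8. The allene 10 is both C–H acidic and electrophilic at its central carbon, so it may oligomerise under the amine base during the dehydration or on isolation. The fallback sets out from 9 and comes back at 11. Tf2O and i-Pr2NEt in CH2Cl2 at −78 °C should convert 9 into the storable enol triflate 1-tert-butyl 5-methyl (Z)-2-methoxy-3-{[(trifluoromethyl)sulfonyl]oxy}pent-3-enedioate F5. F5 is treated with Et3N in toluene at 0 °C (E1cB elimination of a β-triflyloxy enoate to the allenoate) so that 10 is released only in solution. Without isolation, 7, the phase-transfer catalyst and Cs2CO3 are added as in step 9 to give 11.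

**Further compounds**

F1 | step 12 | methyl (2R)-2-{[(3R)-3-(benzyloxy)-2,2-dimethylchroman-6-yl]methyl}-3-bromo-4-methoxy-5-oxo-2,5-dihydrofuran-2-carboxylate | COC(=O)[C@@]1(Cc2ccc3c(c2)C[C@@H](OCc2ccccc2)C(C)(C)O3)OC(=O)C(OC)=C1Br
F2 | step 9 | 1-tert-butyl 5-methyl (aR)-4-{[(3R)-3-(benzyloxy)-2,2-dimethylchroman-6-yl]methyl}-2-methoxypenta-2,3-dienedioate | COC(=O)C(Cc1ccc2c(c1)C[C@@H](OCc1ccccc1)C(C)(C)O2)=[C@@]=C(OC)C(=O)OC(C)(C)C
F3 | step 9 | (aR)-4-{[(3R)-3-(benzyloxy)-2,2-dimethylchroman-6-yl]methyl}-2-methoxy-5-methoxy-5-oxopenta-2,3-dienoic acid | COC(=O)C(Cc1ccc2c(c1)C[C@@H](OCc1ccccc1)C(C)(C)O2)=[C@@]=C(OC)C(=O)O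
F4 | step 9 | 1-phenylethylammonium (aS)-4-{[(3R)-3-(benzyloxy)-2,2-dimethylchroman-6-yl]methyl}-2-methoxy-5-methoxy-5-oxopenta-2,3-dienoate (one enantiomer of the amine, whose configuration the SMILES omits) | COC(=O)C(Cc1ccc2c(c1)C[C@@H](OCc1ccccc1)C(C)(C)O2)=[C@]=C(OC)C(=O)[O-].CC([NH3+])c1ccccc1
F5 | step 8 | 1-tert-butyl 5-methyl (Z)-2-methoxy-3-{[(trifluoromethyl)sulfonyl]oxy}pent-3-enedioate | COC(=O)/C=C(\OS(=O)(=O)C(F)(F)F)C(OC)C(=O)OC(C)(C)C
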